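**Retrosynthetic overview**
- Target ⇒ C2-symmetric bis(2-isopropoxy-5-methoxy-6-methylquinone): the methyl ether of one ring is hydrolysed (ring A keeps OMe, ring B becomes the dihydroxyquinone), then BCl3 removes both isopropyl groups.
- Both quinone rings ⇒ formed together, in one operation, by twofold 4π-opening/6π-closure of a bis(4-alkenyl-4-hydroxycyclobutenone), then oxidation.
- Bis(cyclobutenone) ⇒ bis(cyclobutenedione) + 2 × (β-methoxy-α-methylvinyl)lithium.
- Bis(cyclobutenedione) ⇒ C13 di-Grignard reagent (from brassylic acid) + 2 × diisopropyl squarate.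

Assumption: the SMILES has no stereocentre and no stereogenic double bond, so the target is achiral and no enantiocontrol is needed; the linker is read as (CH2)13.

**Step 1**
Reactants: 1 tridecanedioic acid (brassylic acid)
Product: 2 tridecane-1,13-diol
Conditions: BH3·SMe2 (3 equiv), THF, 0 °C → reflux; then 1 M HCl
Reagents that add atoms: none
Why: Borane reduces both carboxylic acids to primary alcohols through acyloxyboranes (borane reduction of acids); no stereocentre is formed.

**Step 2**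
Reactants: 2 tridecane-1,13-diol
Product: 3 1,13-dibromotridecane
Conditions: 48% aq. HBr (excess), conc. H2SO4, reflux
Reagents that add atoms: hydrogen bromide, Br (two molecules per molecule of 2)
Why: Both protonated primary hydroxyls are displaced by bromide (SN2 substitution of an α,ω-diol).

**Step 3**
Reactants: 3 1,13-dibromotridecane (one molecule); 4 diisopropyl squarate (two molecules react per molecule of 3)
Product: 7 3,3'-(tridecane-1,13-diyl)bis[4-(propan-2-yloxy)cyclobut-3-ene-1,2-dione], via BrMg(CH2)13MgBr 5 (not isolated), via bis-carbinol 6 (not isolated)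
Conditions: Mg (2.5 equiv), THF, 40 °C; 4 (3 equiv), THF, −78 → −40 °C, inverse addition; aq. HCl quench; then 12 M HCl (cat.), CH2Cl2, rt
Reagents that add atoms: diisopropyl squarate, CC(C)OC1=C(OC(C)C)C(=O)C1=O (the second molecule of 4 that the other chain end takes up); water, O (its oxygen becomes the new carbonyl oxygen while the carbinol hydroxyl leaves as water)
Why: Each C–MgBr end of 5 adds 1,2 to one carbonyl of a separate squarate molecule (excess 4, inverse addition). Acid then ionises each carbinol and hydrolyses the oxocarbenium ion with loss of isopropanol (Liebeskind cyclobutenedione synthesis); no stereocentre survives.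

**Step 4**
Reactants: 8 2-bromo-1,1-dimethoxypropane
Product: 9 (Z)-2-bromo-1-methoxyprop-1-ene
Conditions: TMSOTf (1.2 equiv), i-Pr2NEt (1.5 equiv), CH2Cl2, −20 °C → rt; spinning-band distillation to isolate the Z isomer
Reagents that add atoms: none
Why: TMSOTf ionises the acetal to an oxocarbenium ion that the amine deprotonates at C2 (Gassman-type acetal-to-enol-ether elimination). An E/Z mixture is expected and only the Z isomer (Br cis to OMe) is carried on, because it alone gives a lithium reagent that cannot undergo anti β-elimination.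

**Step 5**
Reactants: 9 (Z)-2-bromo-1-methoxyprop-1-ene (two molecules react per molecule of 7); 7 3,3'-(tridecane-1,13-diyl)bis[4-(propan-2-yloxy)cyclobut-3-ene-1,2-dione] (one molecule)
Product: 11 2,2'-(tridecane-1,13-diyl)bis{4-hydroxy-4-[(Z)-1-methoxyprop-1-en-2-yl]-3-(propan-2-yloxy)cyclobut-2-en-1-one}, via (1-methoxyprop-1-en-2-yl)lithium 10 (not isolated)
Conditions: 9 (2.6 equiv), t-BuLi (5.2 equiv), Et2O, −78 °C; then 7 (1 equiv), THF, −78 °C; sat. aq. NH4Cl at −78 °C; crude product used at once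
Reagents that add atoms: (Z)-2-bromo-1-methoxyprop-1-ene, CO/C=C(/C)Br (the second molecule of 9 that supplies the alkenyl group of the other ring)
Why: Br/Li exchange with retention gives 10, whose cis OMe chelates Li (as in cis-2-ethoxyvinyllithium). One molecule of 10 adds 1,2 to each ring at the ketone-like carbonyl next to C–OiPr rather than at the vinylogous-ester carbonyl; the two carbinol stereocentres form unselectively and are destroyed in step 6.

**Step 6**
Reactants: 11 2,2'-(tridecane-1,13-diyl)bis{4-hydroxy-4-[(Z)-1-methoxyprop-1-en-2-yl]-3-(propan-2-yloxy)cyclobut-2-en-1-one}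
Product: 14 3,3'-(tridecane-1,13-diyl)bis[5-methoxy-6-methyl-2-(propan-2-yloxy)cyclohexa-2,5-diene-1,4-dione], via bis-dienylketene 12 (not isolated), via bis-hydroquinone 13 (not isolated)
Conditions: PhMe (degassed, 0.01 M), 110 °C, 2 h; then Ag2O, Na2SO4, Et2O, rt
Reagents that add atoms: none
Why: Twofold Liebeskind–Moore ring expansion: conrotatory 4π opening with OH rotating outward places the alkenyl group cis to the ketene. 6π electrocyclisation and enolisation then build both fully substituted hydroquinone rings at once, and Ag2O oxidises them to the quinones; no stereocentre remains.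

**Step 7**
Reactants: 14 3,3'-(tridecane-1,13-diyl)bis[5-methoxy-6-methyl-2-(propan-2-yloxy)cyclohexa-2,5-diene-1,4-dione]
Product: 15 2-hydroxy-3-methyl-5-(propan-2-yloxy)-6-{13-[5-methoxy-4-methyl-3,6-dioxo-2-(propan-2-yloxy)cyclohexa-1,4-dien-1-yl]tridecyl}cyclohexa-2,5-diene-1,4-dione
Conditions: NaOH (1.1 equiv, 0.05 M aq.), THF, 0 °C, stopped at about half conversion of the OMe groups; 1 M HCl; recovered 14 recycled
Reagents that add atoms: sodium hydroxide, [Na+].[OH-] (its oxygen becomes the new ring B hydroxyl oxygen)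
Why: Hydroxide adds to the less hindered methoxy-bearing vinylogous-ester carbon and expels methoxide (addition–elimination), after which that ring is an inert hydroxyquinone anion. The two rings are identical and remote, so about 50% of 15 per pass is the statistical baseline; it may improve if the soap-like mono-anion aggregates and shields its second ring, as in monohydrolysis of symmetric diesters.

**Step 8**
Reactants: 15 2-hydroxy-3-methyl-5-(propan-2-yloxy)-6-{13-[5-methoxy-4-methyl-3,6-dioxo-2-(propan-2-yloxy)cyclohexa-1,4-dien-1-yl]tridecyl}cyclohexa-2,5-diene-1,4-dione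
Product: 16 2,5-dihydroxy-3-[13-(2-hydroxy-5-methoxy-4-methyl-3,6-dioxocyclohexa-1,4-dien-1-yl)tridecyl]-6-methylcyclohexa-2,5-diene-1,4-dione
Conditions: BCl3 (6 equiv), CH2Cl2, −78 → 0 °C; H2O
Reagents that add atoms: none
Why: BCl3 cleaves the secondary O–isopropyl bonds much faster than the O–methyl bond (Lewis-acid ether dealkylation), freeing both hydroxyls next to the chain while ring A keeps its methyl ether.

**Compound list**
1 | tridecanedioic acid (brassylic acid) | OC(=O)CCCCCCCCCCCC(=O)O | starting material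
2 | tridecane-1,13-diol | OCCCCCCCCCCCCCO | intermediate
3 | 1,13-dibromotridecane | BrCCCCCCCCCCCCCBr | intermediate
4 | diisopropyl squarate, 3,4-di(propan-2-yloxy)cyclobut-3-ene-1,2-dione | CC(C)OC1=C(OC(C)C)C(=O)C1=O | starting material
5 | tridecane-1,13-diylbis(magnesium bromide) | Br[Mg]CCCCCCCCCCCCC[Mg]Br | intermediate
6 | 4,4'-(tridecane-1,13-diyl)bis[4-hydroxy-2,3-di(propan-2-yloxy)cyclobut-2-en-1-one], mixture of diastereomers | CC(C)OC1=C(OC(C)C)C(O)(CCCCCCCCCCCCCC2(O)C(OC(C)C)=C(OC(C)C)C2=O)C1=O | intermediate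
7 | 3,3'-(tridecane-1,13-diyl)bis[4-(propan-2-yloxy)cyclobut-3-ene-1,2-dione] | CC(C)OC1=C(CCCCCCCCCCCCCC2=C(OC(C)C)C(=O)C2=O)C(=O)C1=O | intermediate
8 | 2-bromo-1,1-dimethoxypropane (racemic) | CC(Br)C(OC)OC | starting material
9 | (Z)-2-bromo-1-methoxyprop-1-ene | CO/C=C(/C)Br | intermediate
10 | (1-methoxyprop-1-en-2-yl)lithium, Li cis to OMe | CO/C=C(/C)[Li] | intermediate
11 | 2,2'-(tridecane-1,13-diyl)bis{4-hydroxy-4-[(Z)-1-methoxyprop-1-en-2-yl]-3-(propan-2-yloxy)cyclobut-2-en-1-one}, mixture of diastereomers at the two carbinol carbons | CO/C=C(/C)C1(O)C(OC(C)C)=C(CCCCCCCCCCCCCC2=C(OC(C)C)C(O)(/C(C)=C\OC)C2=O)C1=O | intermediate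
12 | 2,2'-(tridecane-1,13-diyl)bis[(3Z,5Z)-4-hydroxy-6-methoxy-5-methyl-3-(propan-2-yloxy)hexa-1,3,5-trien-1-one] | CO/C=C(C)\C(O)=C(OC(C)C)/C(=C=O)CCCCCCCCCCCCCC(=C=O)/C(OC(C)C)=C(/O)\C(C)=C/OC | intermediate
13 | 3,3'-(tridecane-1,13-diyl)bis[5-methoxy-6-methyl-2-(propan-2-yloxy)benzene-1,4-diol] | COc1c(C)c(O)c(OC(C)C)c(CCCCCCCCCCCCCc2c(O)c(OC)c(C)c(O)c2OC(C)C)c1O | intermediate
14 | 3,3'-(tridecane-1,13-diyl)bis[5-methoxy-6-methyl-2-(propan-2-yloxy)cyclohexa-2,5-diene-1,4-dione] | COC1=C(C)C(=O)C(OC(C)C)=C(CCCCCCCCCCCCCC2=C(OC(C)C)C(=O)C(C)=C(OC)C2=O)C1=O | intermediate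
15 | 2-hydroxy-3-methyl-5-(propan-2-yloxy)-6-{13-[5-methoxy-4-methyl-3,6-dioxo-2-(propan-2-yloxy)cyclohexa-1,4-dien-1-yl]tridecyl}cyclohexa-2,5-diene-1,4-dione | COC1=C(C)C(=O)C(OC(C)C)=C(CCCCCCCCCCCCCC2=C(OC(C)C)C(=O)C(C)=C(O)C2=O)C1=O | intermediate
16 | 2,5-dihydroxy-3-[13-(2-hydroxy-5-methoxy-4-methyl-3,6-dioxocyclohexa-1,4-dien-1-yl)tridecyl]-6-methylcyclohexa-2,5-diene-1,4-dione (CNP0107579.0) | COC1=C(C)C(=O)C(O)=C(CCCCCCCCCCCCCC2=C(O)C(=O)C(C)=C(O)C2=O)C1=O | target

**Step count**
Total: 8 steps. Longest linear sequence: 7 steps (steps 1, 2, 3, 5, 6, 7, 8); step 4 is a one-step side branch.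

**Three steps most likely to fail**

Step 5 (β-methoxyvinyllithium addition). The E isomer of 9 would give a lithium species that collapses to propyne and LiOMe, so the reagent depends on isomerically pure 9. Two additions must both succeed, and 11 is an acid-labile hydroxy enol ether. The fallback sets out from 4 (with 5 from step 3) and comes back at 14. It replaces the β-alkoxyvinyllithium by a stable α-alkoxyvinyllithium and reverses the order of the two additions to the squarate. Purchased (Z)-1-methoxyprop-1-ene (CO/C=C\C) is lithiated at the oxygen-bearing carbon (t-BuLi, THF, −78 → −10 °C) to (Z)-(1-methoxyprop-1-en-1-yl)lithium F1. This adds to 4 at −78 °C and the alkoxide is capped with Me3SiCl to give 4-[(Z)-1-methoxyprop-1-en-1-yl]-2,3-di(propan-2-yloxy)-4-[(trimethylsilyl)oxy]cyclobut-2-en-1-one F2. BrMg(CH2)13MgBr 5 (0.45 equiv) adds to the remaining carbonyl of two molecules of F2 to give 1,1'-(tridecane-1,13-diyl)bis{4-[(Z)-1-methoxyprop-1-en-1-yl]-2,3-di(propan-2-yloxy)-4-[(trimethylsilyl)oxy]cyclobut-2-en-1-ol} F3. On brief cold dilute HCl work-up F3 loses isopropanol with 1,3-transposition to the regio-reversed 3,3'-(tridecane-1,13-diyl)bis{4-[(Z)-1-methoxyprop-1-en-1-yl]-2-(propan-2-yloxy)-4-[(trimethylsilyl)oxy]cyclobut-2-en-1-one} F4. Heating F4 (PhMe, 110 °C) gives, by the same twofold ring expansion, 3,3'-(tridecane-1,13-diyl)bis{5-methoxy-6-methyl-2-(propan-2-yloxy)-4-[(trimethylsilyl)oxy]phenol} F5, which (NH4)2Ce(NO3)6 in MeCN/H2O oxidises to 14.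

Step 6 (twofold ring expansion). Both ends must follow the same pathway. The ketene can be trapped by the free hydroxyl (butenolide), the dienone can lose methanol instead of enolising, and traces of acid dehydrate 11. The fallback sets out from 11 and comes back at 14. Both carbinols are capped (Me3SiCl, imidazole, DMF, 0 °C) to give 2,2'-(tridecane-1,13-diyl)bis{4-[(Z)-1-methoxyprop-1-en-2-yl]-3-(propan-2-yloxy)-4-[(trimethylsilyl)oxy]cyclobut-2-en-1-one} F6, in which the ketene has no hydroxyl to attack. Thermolysis (PhMe, 110 °C) then gives 2,2'-(tridecane-1,13-diyl)bis{6-methoxy-5-methyl-3-(propan-2-yloxy)-4-[(trimethylsilyl)oxy]phenol} F7, and (NH4)2Ce(NO3)6 in MeCN/H2O oxidises it with loss of silicon to 14.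

Step 7 (hydrolysis of one ring only). This is the weakest step of the route. The rings are identical and 13 carbons apart, so about 50% per pass is the ceiling unless aggregation helps, and hydroxide could attack the OiPr-bearing carbon instead. The fallback sets out from 14 and comes back at 16 by reversing the order of the two deprotections; it is still statistical but avoids the regiochemical question. BCl3 (CH2Cl2, −78 → 0 °C) first removes both isopropyl groups to give 3,3'-(tridecane-1,13-diyl)bis(2-hydroxy-5-methoxy-6-methylcyclohexa-2,5-diene-1,4-dione) F8. One of its two methyl ethers is then hydrolysed under forcing conditions on the dianion (2 M NaOH, dioxane, 80 °C, argon, stopped at half conversion). The mixture is separated by acidity (ring B is the stronger acid) to give 16, and recovered F8 is recycled.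

**Further compounds**
F1 | step 5 | (Z)-(1-methoxyprop-1-en-1-yl)lithium | CO/C([Li])=C\C
F2 | step 5 | 4-[(Z)-1-methoxyprop-1-en-1-yl]-2,3-di(propan-2-yloxy)-4-[(trimethylsilyl)oxy]cyclobut-2-en-1-one | CO/C(=C\C)C1(O[Si](C)(C)C)C(OC(C)C)=C(OC(C)C)C1=O
F3 | step 5 | 1,1'-(tridecane-1,13-diyl)bis{4-[(Z)-1-methoxyprop-1-en-1-yl]-2,3-di(propan-2-yloxy)-4-[(trimethylsilyl)oxy]cyclobut-2-en-1-ol} | CO/C(=C\C)C1(O[Si](C)(C)C)C(OC(C)C)=C(OC(C)C)C1(O)CCCCCCCCCCCCCC1(O)C(OC(C)C)=C(OC(C)C)C1(O[Si](C)(C)C)/C(OC)=C/C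
F4 | step 5 | 3,3'-(tridecane-1,13-diyl)bis{4-[(Z)-1-methoxyprop-1-en-1-yl]-2-(propan-2-yloxy)-4-[(trimethylsilyl)oxy]cyclobut-2-en-1-one} | CO/C(=C\C)C1(O[Si](C)(C)C)C(=O)C(OC(C)C)=C1CCCCCCCCCCCCCC1=C(OC(C)C)C(=O)C1(O[Si](C)(C)C)/C(OC)=C/C
F5 | step 5 | 3,3'-(tridecane-1,13-diyl)bis{5-methoxy-6-methyl-2-(propan-2-yloxy)-4-[(trimethylsilyl)oxy]phenol} | COc1c(C)c(O)c(OC(C)C)c(CCCCCCCCCCCCCc2c(O[Si](C)(C)C)c(OC)c(C)c(O)c2OC(C)C)c1O[Si](C)(C)C
F6 | step 6 | 2,2'-(tridecane-1,13-diyl)bis{4-[(Z)-1-methoxyprop-1-en-2-yl]-3-(propan-2-yloxy)-4-[(trimethylsilyl)oxy]cyclobut-2-en-1-one} | CO/C=C(/C)C1(O[Si](C)(C)C)C(OC(C)C)=C(CCCCCCCCCCCCCC2=C(OC(C)C)C(O[Si](C)(C)C)(/C(C)=C\OC)C2=O)C1=O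
F7 | step 6 | 2,2'-(tridecane-1,13-diyl)bis{6-methoxy-5-methyl-3-(propan-2-yloxy)-4-[(trimethylsilyl)oxy]phenol} | COc1c(C)c(O[Si](C)(C)C)c(OC(C)C)c(CCCCCCCCCCCCCc2c(O)c(OC)c(C)c(O[Si](C)(C)C)c2OC(C)C)c1O
F8 | step 7 | 3,3'-(tridecane-1,13-diyl)bis(2-hydroxy-5-methoxy-6-methylcyclohexa-2,5-diene-1,4-dione) | COC1=C(C)C(=O)C(O)=C(CCCCCCCCCCCCCC2=C(O)C(=O)C(C)=C(OC)C2=O)C1=O
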